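At late times the ochre and amber runs read alike as fractions of their charge, though the amber run held 4.00 times the substrate of the ochre run. The flask, charged between them with the same free catalyst, is therefore booked from their means.

| flask | substrate | free catalyst | remark | time |
|---|---|---|---|---|
| ochre | 0.025 M | 50 µM | run made earlier |  |
| amber | 0.10 M | 50 µM | run made earlier |  |
| flask | 0.050 M | 50 µM |  | 4.0 min |

| run | time / min | target / % | isomer of the product / % |
|---|---|---|---|
| ochre | 0.250 | 9 | 5 |
| ochre | 0.417 | 13 | 9 |
| ochre | 0.667 | 14 | 6 |
| ochre | 1.33 | 19 | 12 |
| ochre | 2.00 | 18 | 9 |
| ochre | 3.00 | 21 | 11 |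
| amber | 0.250 | 6 | 5 |
| amber | 0.417 | 13 | 7 |
| amber | 0.667 | 14 | 7 |
| amber | 1.33 | 18 | 10 |
| amber | 2.00 | 19 | 12 |
| amber | 3.00 | 20 | 10 |

(scatter of a reading: 1.5 percentage points)

* the target in the flask at 4.0 min, as a percentage of the substrate charged
* the isomer of the product in the flask at 4.0 min, as a percentage of the substrate charged
* the substrate in the flask at 4.0 min, as a percentage of the substrate charged



Ledger of the substrate charged, an own reckoning:

1. Pool. Target plus isomer of the product averages 0.295 of the charge at 1.33 min and 0.310 at 3.00 min. Over the readings at 2.00 min and 3.00 min it averages 0.300, and this entry is carried unchanged to 4.0 min.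

2. Split. Isomer of the product per target, taken as an apparent equilibrium constant of their interchange, reads 0.538 over those late readings. At 0.250 min and 0.417 min it reads 0.634, so the interchange of the two is treated as fast and in balance.

3. Target. The pool divided by one plus the split gives 0.195.

4. Isomer of the product. The target entry times the split gives 0.105.

5. Substrate. With no other product assumed, the books close at 0.700.

The forecast gives 20.5% target, 10.5% isomer of the product and 69% substrate, noting that “The target-to-isomer ratio stays near 2:1 throughout”. Its pool is 31.0%, so it differs from the ledger by 1 percentage point in target.

The flask holds 20.9% target, 10.5% isomer of the product and 68.6% substrate at 4.0 min.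

    substrate + free catalyst ⇌ target + free catalyst, rate k1*[substrate]*[free catalyst] forward; the back reaction follows from the equilibrium constant (K = 0.330, k = 105 /M/s)
    target + free catalyst ⇌ isomer of the product + free catalyst, rate k2*[free catalyst]*[target] forward; the back reaction follows from the equilibrium constant (K = 0.500, k = 3900 /M/s)
    isomer of the product + free catalyst ⇌ substrate + free catalyst, rate k3*[free catalyst]*[isomer of the product] forward; the back reaction follows from the equilibrium constant (k = 944 /M/s)
    free catalyst + target → spent catalyst A (k = 0.430 /M/s)
    free catalyst → spent catalyst B (k = 0.00946 /s)

In the flask the free catalyst is down to 4.04% of the catalyst charged at that time, and the substrate goes from 68.9% at 3.00 min to 68.4% at 40.0 min. The split times the target of the flask gives 11.2% against 10.5% of isomer of the product. The neighbour charged with 1.2 × 10⁻⁵ M of free catalyst holds 11.9% target at 4.0 min; the split makes that 6.40% of isomer of the product, and the neighbour holds 6.35%.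

The numbers in the tables are simulated on assumed constants.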